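**Plan**
1. Cuts: the six O-benzyl groups; the interflavan bond C4(upper)–C8(lower), made from an 8-lithio lower flavan and an upper flavan-4-one, the C4–OH then replaced by H; in the lower unit C3–OH goes back to a C3 ketone whose oxygen stands in for a formyl group; ring C of the lower unit is then cut at C3–C4 (aldol) and O1–C2 (oxa-Michael).
2. Enabling feature: in the lower flavan-3-ol, C4 sits on ring A (at C4a) ortho to the ring oxygen O1 (on C8a), so ring A plus C4 is a salicylaldehyde; C2–C3 with the C2 aryl is a cinnamaldehyde, whose formyl carbon on C3 makes C3 an enamine nucleophile and is later exchanged for oxygen.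
3. Forward: lower ring C arises first, in one amine-catalysed domino step closed by the C3–C4 aldol bond; then formyl to oxygen (Baeyer–Villiger), ketone to cis-alcohol, O-benzylation and C8 bromination.
4. Upper ring C is taken ready-made from a chromone (asymmetric aryl addition at C2); the halves are joined as C8–Li plus C4=O, the carbinol is reduced ionically, and all benzyl ethers are removed last.
5. Stereochemistry: lower C2 from the diarylprolinol silyl ether catalyst; lower C3 from C2 (bulky hydride, 2,3-cis); upper C2 from the Pd/pyridine-oxazoline catalyst; upper C4 from upper C2 (axial hydride delivery to the C4 cation, 2,4-cis).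

Key step: step 3

Assumption: the sense of induction in steps 3 and 9 follows the usual models for these catalyst classes ((S)-amine gives 2R in step 3; (R)-ligand gives 2S in step 9, by analogy with cyclic enones).

**Step 1**
Reactants: 1 2,4,6-trihydroxybenzaldehyde
Product: 2 2,4-bis(benzyloxy)-6-hydroxybenzaldehyde
Conditions: BnBr (2.0 equiv), K2CO3, DMF, 0 °C to rt
Reagents that add atoms: benzyl bromide, BrCc1ccccc1
Why: Williamson ether synthesis in which the para hydroxyl and one ortho hydroxyl are alkylated, while the last ortho hydroxyl, held in a strong hydrogen bond to the formyl group, is the least nucleophilic and should stay free with two equivalents of bromide.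

**Step 2**
Reactants: 3 4-(benzyloxy)benzaldehyde; 4 (triphenylphosphoranylidene)acetaldehyde
Product: 5 (E)-3-[4-(benzyloxy)phenyl]prop-2-enal
Conditions: toluene, 80 °C
Reagents that add atoms: none
Why: Wittig reaction of a stabilised ylide with an aromatic aldehyde, which should give the (E)-enal, one equivalent of ylide limiting a second homologation.

**Step 3**
Reactants: 2 2,4-bis(benzyloxy)-6-hydroxybenzaldehyde; 5 (E)-3-[4-(benzyloxy)phenyl]prop-2-enal
Product: 8 (2R)-5,7-bis(benzyloxy)-2-[4-(benzyloxy)phenyl]-2H-chromene-3-carbaldehyde, via oxa-Michael adduct 6 (not isolated), via aldol 7 (not isolated)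
Conditions: (S)-2-[diphenyl(trimethylsilyloxy)methyl]pyrrolidine (20 mol%), 2-nitrobenzoic acid (20 mol%), 4 Å molecular sieves, toluene, rt
Reagents that add atoms: none
Why: The amine and enal 5 form an E-configured s-trans iminium ion; the acidic phenol O1–H of 2 adds to its β-carbon (oxa-Michael addition, giving the O1–C2 bond and the C2 stereocentre), and the resulting enamine attacks the neighbouring formyl carbon on ring A (intramolecular aldol addition), which closes ring C through the C3–C4 bond before water and the catalyst are lost. The closest known reaction type is the diarylprolinol silyl ether catalysed domino oxa-Michael/aldol condensation of salicylaldehydes with cinnamaldehydes to 2-aryl-2H-chromene-3-carbaldehydes. Ring C closes in a 6-(enolexo)-exo-trig mode, with the enamine carbon (C3) as nucleophile and the aryl aldehyde carbon (C4) as electrophile. C2, the only stereocentre kept, is set by the catalyst, whose diphenyl(silyloxy)methyl group covers one face of the iminium ion so that the phenol attacks the other (2R expected from the (S)-amine); the transient C3 and C4 centres of 7 are erased by dehydration. The step needs enantiofacial control and a clean choice of partners: the amine should condense with the unhindered enal and not with the doubly ortho-substituted, hydrogen-bonded aldehyde of 2, only one phenol of 2 is free, and the dehydration to the conjugated aldehyde pulls the reversible oxa-Michael equilibrium forward. The formyl carbon left on C3 is the helper that step 4 exchanges for oxygen.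

**Step 4**
Reactants: 8 (2R)-5,7-bis(benzyloxy)-2-[4-(benzyloxy)phenyl]-2H-chromene-3-carbaldehyde
Product: 10 (2R)-5,7-bis(benzyloxy)-2-[4-(benzyloxy)phenyl]chroman-3-one, via enol formate 9 (not isolated)
Conditions: 30% aq. H2O2, (2-O2NC6H4Se)2 (5 mol%), CH2Cl2, rt; then KHCO3, MeOH–H2O, 0 °C
Reagents that add atoms: hydrogen peroxide, OO
Why: Baeyer–Villiger oxidation of an α,β-unsaturated aldehyde by the peroxyseleninic acid formed in the flask, in which the electron-rich vinyl group should migrate in preference to hydride to give the enol formate, whose mild cleavage gives the C3 ketone by protonation at C4 and leaves C2 untouched.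

**Step 5**
Reactants: 10 (2R)-5,7-bis(benzyloxy)-2-[4-(benzyloxy)phenyl]chroman-3-one
Product: 11 (2R,3R)-5,7-bis(benzyloxy)-2-[4-(benzyloxy)phenyl]chroman-3-ol
Conditions: LiBH(s-Bu)3 (L-Selectride), LiBr, THF, −78 °C; then H2O
Reagents that add atoms: none
Why: Diastereoselective ketone reduction in which the bulky hydride attacks C3 equatorially next to the pseudo-equatorial C2 aryl group, so the new C3 hydroxyl should be axial and cis to the aryl group (2,3-cis), as known for flavan-3-ones, under non-enolising conditions that keep C2 intact.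

**Step 6**
Reactants: 11 (2R,3R)-5,7-bis(benzyloxy)-2-[4-(benzyloxy)phenyl]chroman-3-ol
Product: 12 (2R,3R)-3,5,7-tris(benzyloxy)-2-[4-(benzyloxy)phenyl]chromane
Conditions: NaH, BnBr, DMF, 0 °C to rt
Reagents that add atoms: benzyl bromide, BrCc1ccccc1
Why: Williamson ether synthesis on the secondary alkoxide, which masks the only acidic proton before the lithiation and touches no stereocentre.

**Step 7**
Reactants: 12 (2R,3R)-3,5,7-tris(benzyloxy)-2-[4-(benzyloxy)phenyl]chromane
Product: 13 (2R,3R)-3,5,7-tris(benzyloxy)-2-[4-(benzyloxy)phenyl]-8-bromochromane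
Conditions: NBS (1.0 equiv), CH2Cl2, −40 °C to 0 °C
Reagents that add atoms: N-bromosuccinimide, O=C1CCC(=O)N1Br
Why: Electrophilic aromatic bromination, for which C8 of 5,7-dialkoxyflavans (between O1 and the C7 ether) is the established site of attack, ring A being far more electron-rich than the 4-alkoxyphenyl ring.

**Step 8**
Reactants: 14 7-hydroxy-4H-chromen-4-one
Product: 15 7-(benzyloxy)-4H-chromen-4-one
Conditions: BnBr, K2CO3, acetone, reflux
Reagents that add atoms: benzyl bromide, BrCc1ccccc1
Why: Williamson ether synthesis on the acidic vinylogous-acid phenol, the chromone ring being stable to carbonate.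

**Step 9**
Reactants: 15 7-(benzyloxy)-4H-chromen-4-one; 16 4-(benzyloxy)phenylboronic acid
Product: 17 (2S)-7-(benzyloxy)-2-[4-(benzyloxy)phenyl]chroman-4-one
Conditions: Pd(OCOCF3)2 (5 mol%), (R)-4-tert-butyl-2-(pyridin-2-yl)-4,5-dihydrooxazole (6 mol%), NH4PF6 (30 mol%), H2O (5 equiv), ClCH2CH2Cl, 60 °C
Reagents that add atoms: none
Why: Palladium-catalysed asymmetric conjugate addition of an arylboronic acid to a chromone, in which the aryl–palladium species adds across C2=C3 on the face chosen by the pyridine-oxazoline ligand and the palladium enolate is protonated, so C2 is set by the catalyst and no base is present that could open the flavanone.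

**Step 10**
Reactants: 13 (2R,3R)-3,5,7-tris(benzyloxy)-2-[4-(benzyloxy)phenyl]-8-bromochromane; 17 (2S)-7-(benzyloxy)-2-[4-(benzyloxy)phenyl]chroman-4-one
Product: 19 (2S)-7-(benzyloxy)-2-[4-(benzyloxy)phenyl]-4-{(2R,3R)-3,5,7-tris(benzyloxy)-2-[4-(benzyloxy)phenyl]chroman-8-yl}chroman-4-ol, via aryllithium 18 (not isolated)
Conditions: n-BuLi (1.05 equiv), THF, −78 °C; then 17, −78 °C to −30 °C; then H2O
Reagents that add atoms: none
Why: Bromine–lithium exchange followed by 1,2-addition of the aryllithium to the ketone, a known way to join an 8-lithioflavan to a flavan-4-one, which fixes the C4–C8 link without regiochemical doubt; the new C4 carbinol centre may form as an epimer mixture because it is made planar again in step 11.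

**Step 11**
Reactants: 19 (2S)-7-(benzyloxy)-2-[4-(benzyloxy)phenyl]-4-{(2R,3R)-3,5,7-tris(benzyloxy)-2-[4-(benzyloxy)phenyl]chroman-8-yl}chroman-4-ol
Product: 21 (2S,4S)-7-(benzyloxy)-2-[4-(benzyloxy)phenyl]-4-{(2R,3R)-3,5,7-tris(benzyloxy)-2-[4-(benzyloxy)phenyl]chroman-8-yl}chromane, via benzylic cation 20 (not isolated)
Conditions: Et3SiH, CF3CO2H, CH2Cl2, −40 °C to 0 °C
Reagents that add atoms: none
Why: Ionic hydrogenation of a tertiary diaryl carbinol, in which acid ionises C4 to a doubly aryl-stabilised cation and the silane should deliver hydride axially, so the large C4 aryl group ends equatorial and cis to the equatorial C2 aryl group (2,4-cis, 4S).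

**Step 12**
Reactants: 21 (2S,4S)-7-(benzyloxy)-2-[4-(benzyloxy)phenyl]-4-{(2R,3R)-3,5,7-tris(benzyloxy)-2-[4-(benzyloxy)phenyl]chroman-8-yl}chromane
Product: 22 (2R,3R)-8-[(2S,4S)-7-hydroxy-2-(4-hydroxyphenyl)chroman-4-yl]-2-(4-hydroxyphenyl)chromane-3,5,7-triol
Conditions: H2 (1 atm), Pd(OH)2/C, THF–MeOH, rt
Reagents that add atoms: none
Why: Catalytic hydrogenolysis of the five aryl benzyl ethers and the one alkyl benzyl ether, conditions under which the cyclic flavan C2–O1 ethers and the diarylmethine C4 normally survive, so no stereocentre should be touched.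

**Compound list**
1 | 2,4,6-trihydroxybenzaldehyde | O=Cc1c(O)cc(O)cc1O | starting material
2 | 2,4-bis(benzyloxy)-6-hydroxybenzaldehyde | O=Cc1c(O)cc(OCc2ccccc2)cc1OCc1ccccc1 | intermediate
3 | 4-(benzyloxy)benzaldehyde | O=Cc1ccc(OCc2ccccc2)cc1 | starting material
4 | (triphenylphosphoranylidene)acetaldehyde | O=CC=P(c1ccccc1)(c1ccccc1)c1ccccc1 | starting material
5 | (E)-3-[4-(benzyloxy)phenyl]prop-2-enal | O=C/C=C/c1ccc(OCc2ccccc2)cc1 | intermediate
6 | (3S)-3-[3,5-bis(benzyloxy)-2-formylphenoxy]-3-[4-(benzyloxy)phenyl]propanal (oxa-Michael adduct, held as its enamine with the catalyst; not isolated) | O=Cc1c(OCc2ccccc2)cc(OCc2ccccc2)cc1O[C@H](c1ccc(OCc2ccccc2)cc1)CC=O | intermediate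
7 | (2S)-5,7-bis(benzyloxy)-2-[4-(benzyloxy)phenyl]-4-hydroxychromane-3-carbaldehyde (aldol, C3 and C4 as formed; not isolated) | O=CC1C(O)c2c(OCc3ccccc3)cc(OCc3ccccc3)cc2O[C@@H]1c1ccc(OCc2ccccc2)cc1 | intermediate
8 | (2R)-5,7-bis(benzyloxy)-2-[4-(benzyloxy)phenyl]-2H-chromene-3-carbaldehyde | O=CC1=Cc2c(OCc3ccccc3)cc(OCc3ccccc3)cc2O[C@@H]1c1ccc(OCc2ccccc2)cc1 | intermediate
9 | (2R)-5,7-bis(benzyloxy)-2-[4-(benzyloxy)phenyl]-2H-chromen-3-yl formate (not isolated) | O=COC1=Cc2c(OCc3ccccc3)cc(OCc3ccccc3)cc2O[C@@H]1c1ccc(OCc2ccccc2)cc1 | intermediate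
10 | (2R)-5,7-bis(benzyloxy)-2-[4-(benzyloxy)phenyl]chroman-3-one | O=C1Cc2c(OCc3ccccc3)cc(OCc3ccccc3)cc2O[C@@H]1c1ccc(OCc2ccccc2)cc1 | intermediate
11 | (2R,3R)-5,7-bis(benzyloxy)-2-[4-(benzyloxy)phenyl]chroman-3-ol | O[C@@H]1Cc2c(OCc3ccccc3)cc(OCc3ccccc3)cc2O[C@@H]1c1ccc(OCc2ccccc2)cc1 | intermediate
12 | (2R,3R)-3,5,7-tris(benzyloxy)-2-[4-(benzyloxy)phenyl]chromane | c1ccccc1CO[C@@H]1Cc2c(OCc3ccccc3)cc(OCc3ccccc3)cc2O[C@@H]1c1ccc(OCc2ccccc2)cc1 | intermediate
13 | (2R,3R)-3,5,7-tris(benzyloxy)-2-[4-(benzyloxy)phenyl]-8-bromochromane | c1ccccc1CO[C@@H]1Cc2c(OCc3ccccc3)cc(OCc3ccccc3)c(Br)c2O[C@@H]1c1ccc(OCc2ccccc2)cc1 | intermediate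
14 | 7-hydroxy-4H-chromen-4-one | O=c1ccoc2cc(O)ccc12 | starting material
15 | 7-(benzyloxy)-4H-chromen-4-one | O=c1ccoc2cc(OCc3ccccc3)ccc12 | intermediate
16 | 4-(benzyloxy)phenylboronic acid | OB(O)c1ccc(OCc2ccccc2)cc1 | starting material
17 | (2S)-7-(benzyloxy)-2-[4-(benzyloxy)phenyl]chroman-4-one | c1ccccc1COc1ccc([C@@H]2CC(=O)c3ccc(OCc4ccccc4)cc3O2)cc1 | intermediate
18 | {(2R,3R)-3,5,7-tris(benzyloxy)-2-[4-(benzyloxy)phenyl]chroman-8-yl}lithium (not isolated) | c1ccccc1CO[C@@H]1Cc2c(OCc3ccccc3)cc(OCc3ccccc3)c([Li])c2O[C@@H]1c1ccc(OCc2ccccc2)cc1 | intermediate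
19 | (2S)-7-(benzyloxy)-2-[4-(benzyloxy)phenyl]-4-{(2R,3R)-3,5,7-tris(benzyloxy)-2-[4-(benzyloxy)phenyl]chroman-8-yl}chroman-4-ol (C4 epimers) | c1ccccc1COc1ccc([C@@H]2CC(O)(c3c(OCc4ccccc4)cc(OCc4ccccc4)c4c3O[C@H](c3ccc(OCc5ccccc5)cc3)[C@H](OCc3ccccc3)C4)c3ccc(OCc4ccccc4)cc3O2)cc1 | intermediate
20 | (2S)-7-(benzyloxy)-2-[4-(benzyloxy)phenyl]-4-{(2R,3R)-3,5,7-tris(benzyloxy)-2-[4-(benzyloxy)phenyl]chroman-8-yl}chroman-4-ylium trifluoroacetate (not isolated) | c1ccccc1COc1ccc([C@@H]2C[C+](c3c(OCc4ccccc4)cc(OCc4ccccc4)c4c3O[C@H](c3ccc(OCc5ccccc5)cc3)[C@H](OCc3ccccc3)C4)c3ccc(OCc4ccccc4)cc3O2)cc1.[O-]C(=O)C(F)(F)F | intermediate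
21 | (2S,4S)-7-(benzyloxy)-2-[4-(benzyloxy)phenyl]-4-{(2R,3R)-3,5,7-tris(benzyloxy)-2-[4-(benzyloxy)phenyl]chroman-8-yl}chromane | c1ccccc1COc1ccc([C@@H]2C[C@H](c3c(OCc4ccccc4)cc(OCc4ccccc4)c4c3O[C@H](c3ccc(OCc5ccccc5)cc3)[C@H](OCc3ccccc3)C4)c3ccc(OCc4ccccc4)cc3O2)cc1 | intermediate
22 | (2R,3R)-8-[(2S,4S)-7-hydroxy-2-(4-hydroxyphenyl)chroman-4-yl]-2-(4-hydroxyphenyl)chromane-3,5,7-triol | Oc1ccc([C@@H]2C[C@H](c3c(O)cc(O)c4c3O[C@H](c3ccc(O)cc3)[C@H](O)C4)c3ccc(O)cc3O2)cc1 | target

**Step count:** 12 steps in total. The longest linear sequence is 9 steps (1, 3, 4, 5, 6, 7, 10, 11, 12).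

**Steps most likely to fail**

1. Step 3. The aldol closure onto the doubly ortho-substituted, hydrogen-bonded and electron-rich formyl group may be slower than the retro-oxa-Michael reaction. Conversion would then stall, and the enantiomeric purity would erode through the reversible first step or through electrocyclic opening of the chromene. Fallback, setting out from 2 and 3 and returning at 10: Henry condensation of 3 with nitromethane (NH4OAc, AcOH, 100 °C) would give (E)-1-(benzyloxy)-4-(2-nitrovinyl)benzene F1. Compound 2 and F1, under a chiral pyrrolidine-type secondary amine with salicylic acid, would undergo a domino oxa-Michael/Henry reaction and dehydration. Ring C is again closed across C3–C4, now by nitro-aldol addition of the much more nucleophilic nitronate, to give (2R)-5,7-bis(benzyloxy)-2-[4-(benzyloxy)phenyl]-3-nitro-2H-chromene F2, enriched by crystallisation if needed. Reduction and hydrolysis of the nitroalkene with CrCl2 (divalent chromium) in aqueous HCl/THF would then give ketone 10, so steps 2 to 4 are bypassed.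

2. Step 4. Epoxidation of the electron-rich C3=C4 bond, or migration of hydride instead of the vinyl group, may outrun the wanted oxygen insertion. Enolisation of the ketone towards C2 during formate cleavage would erode the C2 centre. Fallback, setting out from 8 and returning at 10: Pinnick oxidation (NaClO2, NaH2PO4, 2-methylbut-2-ene, t-BuOH–H2O) would give (2R)-5,7-bis(benzyloxy)-2-[4-(benzyloxy)phenyl]-2H-chromene-3-carboxylic acid F3. Curtius rearrangement with diphenylphosphoryl azide and Et3N in toluene (rt, then 80 °C) would pass through (2R)-5,7-bis(benzyloxy)-2-[4-(benzyloxy)phenyl]-2H-chromene-3-carbonyl azide F4 to (2R)-5,7-bis(benzyloxy)-2-[4-(benzyloxy)phenyl]-3-isocyanato-2H-chromene F5. Hydrolysis of F5 in the same flask with dilute aqueous HCl would give ketone 10. This is the classical way from 2H-chromene-3-carboxylic acids to chroman-3-ones.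

3. Step 10. The hindered aryllithium may act as a base, deprotonating C3 of the flavanone and causing ring opening to the chalcone, instead of adding to the carbonyl group.

**Further compounds**
F1 | step 3 | (E)-1-(benzyloxy)-4-(2-nitrovinyl)benzene | O=[N+]([O-])/C=C/c1ccc(OCc2ccccc2)cc1
F2 | step 3 | (2R)-5,7-bis(benzyloxy)-2-[4-(benzyloxy)phenyl]-3-nitro-2H-chromene | O=[N+]([O-])C1=Cc2c(OCc3ccccc3)cc(OCc3ccccc3)cc2O[C@@H]1c1ccc(OCc2ccccc2)cc1
F3 | step 4 | (2R)-5,7-bis(benzyloxy)-2-[4-(benzyloxy)phenyl]-2H-chromene-3-carboxylic acid | OC(=O)C1=Cc2c(OCc3ccccc3)cc(OCc3ccccc3)cc2O[C@@H]1c1ccc(OCc2ccccc2)cc1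
F4 | step 4 | (2R)-5,7-bis(benzyloxy)-2-[4-(benzyloxy)phenyl]-2H-chromene-3-carbonyl azide | [N-]=[N+]=NC(=O)C1=Cc2c(OCc3ccccc3)cc(OCc3ccccc3)cc2O[C@@H]1c1ccc(OCc2ccccc2)cc1
F5 | step 4 | (2R)-5,7-bis(benzyloxy)-2-[4-(benzyloxy)phenyl]-3-isocyanato-2H-chromene | O=C=NC1=Cc2c(OCc3ccccc3)cc(OCc3ccccc3)cc2O[C@@H]1c1ccc(OCc2ccccc2)cc1
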